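At 2.5 d the flask is read, and the question is whether the excess in the product at that time can be taken from the substrate readings of that same time.

all flasks: left-handed substrate 0.35 M; right-handed substrate 0.35 M; racemization catalyst 35 mM
- north-west: partner 0.98 M; free catalyst 12 mM; run made earlier
- north-east: partner 1.5 M; free catalyst 12 mM; run made earlier
- west: partner 0.70 M; free catalyst 18 mM; run made earlier
- flask: partner 0.700 M; free catalyst 12 mM; time 2.5 d

A single-handed free catalyst beside a racemization catalyst is the setting of a dynamic kinetic resolution, and the north-west run has the same catalyst charges as the flask, with more partner, so that run is the guide.

| run | time / d | left-handed substrate / % | right-handed substrate / % |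
|---|---|---|---|
| north-west | 0.250 | 19.1 | 46.2 |
| north-west | 0.417 | 14.8 | 45.2 |
| north-west | 0.833 | 13.5 | 42.9 |
| north-west | 1.67 | 14.7 | 39.4 |
| north-west | 3.00 | 18.2 | 36.6 |
| north-east | 0.625 | 12.7 | 43.3 |
| north-east | 1.25 | 13.9 | 41.0 |
| north-east | 1.67 | 16.5 | 39.9 |
| north-east | 2.50 | 17.9 | 37.2 |
| north-east | 3.00 | 19.8 | 37.5 |
| west | 0.250 | 16.8 | 46.7 |
| west | 0.417 | 12.3 | 44.7 |
| west | 0.833 | 9.6 | 41.5 |
| west | 1.67 | 9.6 | 37.2 |
| west | 3.00 | 13.2 | 34.4 |

(readings scatter by 0.5 percentage points)

- free catalyst is single-handed; left-handed substrate and right-handed substrate are mirror images of each other, charged as a racemate, each of them at the stated concentration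
- the analysis behind the earlier runs scatters by 0.5 percentage points, standard deviation
- an excess is the difference of the two amounts in percent of their sum
- an excess is below zero if the other one leads

No product is read, but what the pair of substrates has lost is product. Between 1.67 d and 3.00 d the north-west pair stands at 54.1% and then 54.8% of the charge, while the gap between the substrates falls from 25 percentage points to 18 points, a larger change. That late fall in the north-west run is therefore read as racemization, at 0.221 d⁻¹ as a reading, so a late gap in that run understates the product difference. At 0.250 d in the north-west run, however, the same rate has acted for a small share of its time scale, and 34.7% has already reacted, against 45.2% at the last reading. So the early excess, the first gap divided by the first loss, is the number to freeze: 27 points over that loss gives 78.1% as a north-west reading, and this is my reckoning for the excess in the product of the flask.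

- part of the left-handed substrate and right-handed substrate charged together that has reacted at 2.5 d
- excess of left-handed product over right-handed product in the product at 2.5 d
- excess of right-handed substrate over left-handed substrate among what is left of the two at 2.5 d

The forecast gives 45.5% reacted, an excess of 45% in the product and an excess of 37.6% among the substrates, on the ground: “By mass balance, the product difference equals this gap.” Its excess in the product lies below mine.

The flask gives 44.2% reacted, an excess of 79.0% in the product and an excess of 37.2% among the substrates; its product excess already stands at 79.2% at 1.25 d.

    partner + free catalyst + left-handed substrate → free catalyst + left-handed product (k = 0.472 M⁻² min⁻¹)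
    partner + free catalyst + right-handed substrate → free catalyst + right-handed product (k = 0.0319 M⁻² min⁻¹)
    left-handed substrate + racemization catalyst ⇌ right-handed substrate + racemization catalyst, rate k3*[racemization catalyst]*[left-handed substrate] forward; the back reaction follows from the equilibrium constant (k = 0.00230 M⁻¹ min⁻¹)
    partner → decomposed reagent (k = 2.79 × 10⁻⁵ min⁻¹)
    free catalyst → spent catalyst A (k = 6.26 × 10⁻⁵ min⁻¹)
    partner + free catalyst → spent catalyst B (k = 0.00370 M⁻¹ min⁻¹)

In the flask the early excess times the conversion gives a product difference of 35 points, while the gap between the substrates at 2.5 d is 21 points.

In the neighbour flask with 0.060 M of racemization catalyst, the early excess again gives about 78.1% in the product; computed, that flask gives 79.5% at a conversion of 44.8%, with an excess of right-handed substrate of 26.7% among what is left of the two.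

The earlier runs and the new flask are simulated with constants of no real substance; scatter was added.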